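The readings stem from a simulated flask for an exercise, noise included.

Your reading at 5.0 d lies far beyond the time in which the fraction still to react in the south flask, taken as the distance of target from its plateau, halves: 2.41 h.

the same everywhere: starting material 0.10 M; catalyst 0.20 mM
- south: protic impurity 0.050 M; the very flask that is asked about, followed so far
- south-west: protic impurity 0.10 M; run made earlier
- flask: protic impurity 0.0500 M; time 5.0 d

south run (percent of the starting material charged)

| time / h | isomer of the product / % | target / % |
|---|---|---|
| 1.50 | 1.9 | 29.5 |
| 5.00 | 9.1 | 58.4 |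
| 8.00 | 11.9 | 68.6 |
| 12.0 | 13.1 | 72.8 |
| 20.0 | 13.5 | 75.7 |
| 25.0 | 13.5 | 75.7 |

south-west run (percent of the starting material charged)

| time / d | isomer of the product / % | target / % |
|---|---|---|
| 0.250 | 6.8 | 62.6 |
| 0.500 | 8.7 | 73.4 |
| 0.833 | 9.8 | 75.2 |
| 1.25 | 9.2 | 75.6 |
| 2.00 | 10.1 | 75.4 |
| 4.00 | 9.8 | 75.7 |

(scatter of a reading: 0.3 percentage points)

- ratio of isomer of the product to target at 3.0 min
- ratio of isomer of the product to target at 5.0 d
- which of isomer of the product and target there is more of at 5.0 d



Two rates then carry the argument. That fraction falls by two routes, and the plateau splits it: in the south flask, target takes 0.218 h⁻¹ and everything else, the leak, takes 0.0700 h⁻¹. Their ratio, 3.12, is the selectivity factor: target made per unit of charge lost to the leak. The south-west flask, with twice the [protic impurity], ends at the same 75.7 % of target. Isomer of the product belongs to the leak, so I expect target ahead at 5.0 d, because the rate to target is the larger. My ratio is the plateau reading, 0.178.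

The forecast gives 0.003 at 3.0 min, 0.178 at 5.0 d and target ahead, holding that “no slow interconversion appears”.

The flask gives 0.00399 and 0.182, with target ahead at 76.0 % against 13.9 %.

    other conformer + protic impurity → quenched substrate (k = 7.56 L mol⁻¹ h⁻¹)
    starting material + catalyst → catalyst + target (k = 1370 L mol⁻¹ h⁻¹)
    starting material ⇌ other conformer (K = 1.50, k = 0.0743 h⁻¹)
    catalyst + other conformer → catalyst + isomer of the product (k = 2990 L mol⁻¹ h⁻¹)
    catalyst ⇌ dormant form (K = 0.380, k = 0.182 h⁻¹)

In the flask, the rate of starting material to target over the forward rate alone to other conformer is 3.7 at the start and 2.9 after 0.0914 d. The first of these paths runs on catalyst and the second does not; for a neighbour flask charged with 8.0 × 10⁻⁴ M, 4.00 times the catalyst, I scale the selectivity factor of 3.12 by that multiple and reckon 12.5, or 92.6 % target, and that neighbour ends at 93.1 %.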